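**Plan**

1. Retrosynthetic cuts, in order: C3–aroyl and C1–prenyl (late lithiations of a bicyclic vinylogous ester), then the C1–C8 bond between the two quaternary carbons (key step), then C5–prenyl and C5–C6 (two alkylations of a Birch diene).
2. Enabling feature: C6–C7(prenyl)–C8Me2 of ring B is a lavandulyl unit attached to C5, and ring A (C1–C2–C3–C4–C5–C9) without its C1/C3 substituents is a masked phloroglucinol whose halves C9/C1 and C4/C3 are equivalent, so C5 is not stereogenic until C1–C8 closes.
3. Forward: ring A enters as 1,5-dimethoxycyclohexa-1,4-diene and is made quaternary at C5 with (S)-lavandulyl and prenyl; ring B then closes (C1–C8) in an MHAT radical-polar crossover cyclisation that gives the bicyclo[3.3.1]nonan-9-one directly.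
4. Stereochemistry: C7 is set once, by an Evans deconjugative alkylation that gives (S)-lavandulol; C1 and C5 are relayed from it in the key step (chair closure with the C7-prenyl equatorial, i.e. 7-exo); the later bridgehead substitution retains configuration.
5. Endgame: allylic oxidation at C2, bridgehead prenylation at C1, aroylation at C3, one global deprotection.

Key step: step 8

Remarks on the chemistry: the target is drawn as one enol tautomer of the β-triketone and is expected to exist as the usual tautomer mixture; descriptors refer to the drawn tautomer. Locants are those of the bicyclo[3.3.1]nonane (C1 next to C2=O and C8Me2; C5 next to C4 and C6H2; C9 the bridging ketone). The C1 descriptor changes between 18, 19/21 and 26/27 only because CIP priorities change; the spatial arrangement is the same throughout. Organolithium intermediates are written covalently.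

**Route**

Step 1
Reactants: 1 (S)-4-benzyloxazolidin-2-one; 2 3-methylbut-2-enoyl chloride
Product: 4 (S)-4-benzyl-3-(3-methylbut-2-enoyl)oxazolidin-2-one, via N-lithio oxazolidinone 3 (not isolated)
Conditions: n-BuLi, THF, −78 °C; then 2, −78 → 0 °C
Reagents that add atoms: none
Why: N-acylation of the lithiated Evans auxiliary by the acid chloride; no stereocentre is formed.

Step 2
Reactants: 4 (S)-4-benzyl-3-(3-methylbut-2-enoyl)oxazolidin-2-one; 5 prenyl bromide (1-bromo-3-methylbut-2-ene)
Product: 7 (S)-4-benzyl-3-[(2S)-5-methyl-2-(prop-1-en-2-yl)hex-4-enoyl]oxazolidin-2-one, via sodium Z-dienolate 6 (not isolated)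
Conditions: NaHMDS, THF, −78 °C; then 5, −78 → −40 °C
Reagents that add atoms: none
Why: Evans asymmetric alkylation in its deconjugative form: γ-deprotonation gives the chelated (Z)-dienolate, which should be alkylated at the α-carbon on the face opposite the benzyl group, setting the (S) centre that becomes C7.

Step 3
Reactants: 7 (S)-4-benzyl-3-[(2S)-5-methyl-2-(prop-1-en-2-yl)hex-4-enoyl]oxazolidin-2-one
Product: 8 (S)-lavandulol [(2S)-5-methyl-2-(prop-1-en-2-yl)hex-4-en-1-ol]
Conditions: LiBH4, MeOH (1 equiv), Et2O, 0 °C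
Reagents that add atoms: none
Why: Reductive cleavage of the N-acyl oxazolidinone by hydride attack at the exocyclic carbonyl, which should leave the α-centre and both isolated alkenes untouched.

Step 4
Reactants: 8 (S)-lavandulol
Product: 9 (S)-lavandulyl iodide [(3S)-3-(iodomethyl)-2,6-dimethylhepta-1,5-diene]
Conditions: I2, PPh3, imidazole, CH2Cl2, 0 °C → rt
Reagents that add atoms: iodine, II
Why: Appel-type iodination of the primary alcohol; the stereocentre is not involved.

Step 5
Reactants: 10 1,3-dimethoxybenzene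
Product: 11 1,5-dimethoxycyclohexa-1,4-diene
Conditions: Li, NH3 (l), t-BuOH, THF, −78 → −33 °C
Reagents that add atoms: none
Why: Birch reduction of the resorcinol diether gives the 2,5-dihydro isomer with both enol ethers intact.

Step 6
Reactants: 11 1,5-dimethoxycyclohexa-1,4-diene; 9 (S)-lavandulyl iodide
Product: 13 1,5-dimethoxy-6-[(2R)-5-methyl-2-(prop-1-en-2-yl)hex-4-en-1-yl]cyclohexa-1,4-diene, via 6-lithio diene 12 (not isolated)
Conditions: t-BuLi (1.0 equiv), THF, −78 °C; then 9, −78 → −20 °C
Reagents that add atoms: none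
Why: Deprotonation of the CH2 flanked by both methoxy-bearing carbons gives a pentadienyl anion that should be alkylated (SN2) at its central carbon, forming the C5–C6 bond without touching the side-chain stereocentre.

Step 7
Reactants: 13 1,5-dimethoxy-6-[(2R)-5-methyl-2-(prop-1-en-2-yl)hex-4-en-1-yl]cyclohexa-1,4-diene; 5 prenyl bromide
Product: 15 1,5-dimethoxy-6-(3-methylbut-2-en-1-yl)-6-[(2R)-5-methyl-2-(prop-1-en-2-yl)hex-4-en-1-yl]cyclohexa-1,4-diene, via tertiary dienyllithium 14 (not isolated)
Conditions: t-BuLi, THF, −78 → −40 °C; then 5, −78 °C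
Reagents that add atoms: none
Why: A second deprotonation and alkylation at the same carbon with the reactive allylic bromide makes C5 quaternary; C5 is not stereogenic because the two enol-ether arms are identical.

Step 8
Reactants: 15 1,5-dimethoxy-6-(3-methylbut-2-en-1-yl)-6-[(2R)-5-methyl-2-(prop-1-en-2-yl)hex-4-en-1-yl]cyclohexa-1,4-diene
Product: 18 (1S,5S,7R)-4-methoxy-8,8-dimethyl-5,7-bis(3-methylbut-2-en-1-yl)bicyclo[3.3.1]non-3-en-9-one, via tertiary C8 radical 16 (not isolated), via C9 oxocarbenium ion 17 (not isolated)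
Conditions: Co(II)(salen) complex [N,N′-bis(3,5-di-tert-butylsalicylidene)-1,2-cyclohexanediaminocobalt(II)] (5 mol %), N-fluoro-2,4,6-trimethylpyridinium tetrafluoroborate (1.5 equiv), PhSiH3 (1.2 equiv), 2,6-di-tert-butylpyridine (0.3 equiv), PhCF3, 0 °C; aq. NaHCO3 work-up
Reagents that add atoms: none
Why: Proposed new method: Co(III)–H should transfer a hydrogen atom to the terminal CH2 of the 1,1-disubstituted isopropenyl group (sterically preferred over the four trisubstituted alkenes), and the tertiary C8 radical 16 is oxidised through an alkyl–Co(IV) species to a C8 cation equivalent that is captured by C1, the β-carbon of one methyl enol ether, to give oxocarbenium ion 17, whose O-methyl group passes to the liberated collidine and unveils the C9 ketone. The closest known reaction type is the Co(salen)/N-fluoropyridinium/silane MHAT radical-polar crossover hydrofunctionalisation (hydroalkoxylation with in situ O-dealkylation, hydroarylation, MHAT-initiated cation-olefin bicyclisation through electron-rich alkenes), together with Lewis-acid cyclisation of such bis(enol ether) dienes onto a tertiary carbon; what is new is the union of the two, with an enol-ether carbon terminating the crossover to give a bridged ketone. Ring B (C1–C9–C5–C6–C7–C8) closes in a 6-(enolendo)-exo-tet mode through a chair in which the forming C1–C8 bond is axial on ring A. C8 is not stereogenic, while C1 and C5 become stereogenic in this one event under control of C7: the C7-prenyl must sit equatorial in the chair (axial it would clash 1,3-diaxially with the C5–C4 and C1–C2 bonds under ring A), so only one of the two diastereotopic enol-ether carbons is alkylated and the 7-exo bicycle results. The step needs chemoselective HAT (secured by the unique 1,1-disubstituted alkene), C- rather than O-alkylation (both oxygens flanking C5 are methylated) and capture by the enol ether rather than by the C5-prenyl alkene (the enol ether is by far the stronger π-nucleophile).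

Step 9
Reactants: 18 (1S,5S,7R)-4-methoxy-8,8-dimethyl-5,7-bis(3-methylbut-2-en-1-yl)bicyclo[3.3.1]non-3-en-9-one
Product: 19 (1R,5S,7R)-4-methoxy-8,8-dimethyl-5,7-bis(3-methylbut-2-en-1-yl)bicyclo[3.3.1]non-3-ene-2,9-dione
Conditions: Rh2(cap)4 (1 mol %), t-BuOOH (5 equiv), K2CO3 (0.5 equiv), CH2Cl2, rt
Reagents that add atoms: tert-butyl hydroperoxide, CC(C)(C)OO
Why: Radical allylic oxidation at C2, the only ring CH2 allylic to the enol ether, should turn the enol ether into the vinylogous ester; the prenyl C–H bonds are less activated and no stereocentre is touched.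

Step 10
Reactants: 19 (1R,5S,7R)-4-methoxy-8,8-dimethyl-5,7-bis(3-methylbut-2-en-1-yl)bicyclo[3.3.1]non-3-ene-2,9-dione; 5 prenyl bromide
Product: 21 (1R,5S,7R)-4-methoxy-8,8-dimethyl-1,5,7-tris(3-methylbut-2-en-1-yl)bicyclo[3.3.1]non-3-ene-2,9-dione, via bridgehead lithio species 20 (not isolated)
Conditions: LDA, THF, −78 °C; then 5, −78 → 0 °C
Reagents that add atoms: none
Why: Bridgehead (α′) lithiation of the bicyclic vinylogous ester at C1, which is flanked by the C2 and C9 carbonyls, followed by SN2 alkylation; the bicycle enforces retention at C1.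

Step 11
Reactants: 22 3,4-dihydroxybenzoic acid
Product: 23 tert-butyldimethylsilyl 3,4-bis(tert-butyldimethylsilyloxy)benzoate
Conditions: TBSCl (3.3 equiv), imidazole, DMF, rt
Reagents that add atoms: tert-butyldimethylsilyl chloride, CC(C)(C)[Si](C)(C)Cl
Why: Silylation of both phenols and the acid under standard imidazole catalysis.

Step 12
Reactants: 23 tert-butyldimethylsilyl 3,4-bis(tert-butyldimethylsilyloxy)benzoate
Product: 24 3,4-bis(tert-butyldimethylsilyloxy)benzoyl chloride
Conditions: (COCl)2, DMF (cat.), CH2Cl2, 0 °C → rt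
Reagents that add atoms: oxalyl chloride, O=C(Cl)C(Cl)=O
Why: Silyl esters are converted directly into acid chlorides by the Vilsmeier reagent under neutral conditions, which the aryl silyl ethers should survive.

Step 13
Reactants: 21 (1R,5S,7R)-4-methoxy-8,8-dimethyl-1,5,7-tris(3-methylbut-2-en-1-yl)bicyclo[3.3.1]non-3-ene-2,9-dione; 24 3,4-bis(tert-butyldimethylsilyloxy)benzoyl chloride
Product: 26 (1S,5S,7R)-3-[3,4-bis(tert-butyldimethylsilyloxy)benzoyl]-4-methoxy-8,8-dimethyl-1,5,7-tris(3-methylbut-2-en-1-yl)bicyclo[3.3.1]non-3-ene-2,9-dione, via C3 vinyllithium 25 (not isolated)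
Conditions: LiTMP, THF, −78 °C; then 24, −78 → −20 °C
Reagents that add atoms: none
Why: With both bridgeheads quaternary, the hindered amide base should remove the only acidic proton left (vinylic C3–H of the vinylogous ester), and the vinyllithium is C-acylated by the acid chloride.

Step 14
Reactants: 26 (1S,5S,7R)-3-[3,4-bis(tert-butyldimethylsilyloxy)benzoyl]-4-methoxy-8,8-dimethyl-1,5,7-tris(3-methylbut-2-en-1-yl)bicyclo[3.3.1]non-3-ene-2,9-dione
Product: 27 aristophenone A [(1S,5S,7R)-3-(3,4-dihydroxybenzoyl)-4-hydroxy-8,8-dimethyl-1,5,7-tris(3-methylbut-2-en-1-yl)bicyclo[3.3.1]non-3-ene-2,9-dione]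
Conditions: LiOH·H2O, 1,4-dioxane/H2O, 90 °C, degassed (Ar); then 1 M HCl work-up under Ar
Reagents that add atoms: lithium hydroxide, [Li+].[OH-]
Why: Hydroxide addition–elimination at C4 of the vinylogous methyl ester should unmask the enolised β-triketone (isolated as a stable enolate until acidification) and the same base cleaves both aryl silyl ethers; the prenyl groups and the three stereocentres are inert to base.

**Compound list**

1 | (S)-4-benzyloxazolidin-2-one | O=C1N[C@@H](Cc2ccccc2)CO1 | starting material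
2 | 3-methylbut-2-enoyl chloride | CC(C)=CC(Cl)=O | starting material
3 | N-lithio-(S)-4-benzyloxazolidin-2-one | [Li]N1[C@@H](Cc2ccccc2)COC1=O | intermediate
4 | (S)-4-benzyl-3-(3-methylbut-2-enoyl)oxazolidin-2-one | CC(C)=CC(=O)N1[C@@H](Cc2ccccc2)COC1=O | intermediate
5 | prenyl bromide (1-bromo-3-methylbut-2-ene) | CC(C)=CCBr | starting material
6 | sodium (Z)-dienolate of 4 | C=C(C)/C=C(\[O-])N1[C@@H](Cc2ccccc2)COC1=O.[Na+] | intermediate
7 | (S)-4-benzyl-3-[(2S)-5-methyl-2-(prop-1-en-2-yl)hex-4-enoyl]oxazolidin-2-one | CC(C)=CC[C@H](C(=O)N1[C@@H](Cc2ccccc2)COC1=O)C(C)=C | intermediate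
8 | (S)-lavandulol | CC(C)=CC[C@H](CO)C(C)=C | intermediate
9 | (S)-lavandulyl iodide | CC(C)=CC[C@H](CI)C(C)=C | intermediate
10 | 1,3-dimethoxybenzene | COc1cccc(OC)c1 | starting material
11 | 1,5-dimethoxycyclohexa-1,4-diene | COC1=CCC=C(OC)C1 | intermediate
12 | 6-lithio-1,5-dimethoxycyclohexa-1,4-diene | [Li]C1C(OC)=CCC=C1OC | intermediate
13 | 1,5-dimethoxy-6-[(2R)-5-methyl-2-(prop-1-en-2-yl)hex-4-en-1-yl]cyclohexa-1,4-diene | COC1=CCC=C(OC)C1C[C@@H](CC=C(C)C)C(C)=C | intermediate
14 | 6-lithio derivative of 13 | [Li]C1(C[C@@H](CC=C(C)C)C(C)=C)C(OC)=CCC=C1OC | intermediate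
15 | 1,5-dimethoxy-6-(3-methylbut-2-en-1-yl)-6-[(2R)-5-methyl-2-(prop-1-en-2-yl)hex-4-en-1-yl]cyclohexa-1,4-diene | COC1=CCC=C(OC)C1(CC=C(C)C)C[C@@H](CC=C(C)C)C(C)=C | intermediate
16 | tertiary C8 radical from 15 (H added to the isopropenyl CH2) | COC1=CCC=C(OC)C1(CC=C(C)C)C[C@@H](CC=C(C)C)[C](C)C | intermediate
17 | C9 O-methyl oxocarbenium tetrafluoroborate of the closed bicycle | CC(C)=CC[C@@H]1C[C@]2(CC=C(C)C)C(=[O+]C)[C@@H](CC=C2OC)C1(C)C.F[B-](F)(F)F | intermediate
18 | (1S,5S,7R)-4-methoxy-8,8-dimethyl-5,7-bis(3-methylbut-2-en-1-yl)bicyclo[3.3.1]non-3-en-9-one | CC(C)=CC[C@@H]1C[C@]2(CC=C(C)C)C(=O)[C@@H](CC=C2OC)C1(C)C | intermediate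
19 | (1R,5S,7R)-4-methoxy-8,8-dimethyl-5,7-bis(3-methylbut-2-en-1-yl)bicyclo[3.3.1]non-3-ene-2,9-dione | CC(C)=CC[C@@H]1C[C@]2(CC=C(C)C)C(=O)[C@@H](C(=O)C=C2OC)C1(C)C | intermediate
20 | C1 bridgehead lithio derivative of 19 | CC(C)=CC[C@@H]1C[C@]2(CC=C(C)C)C(=O)[C@@]([Li])(C(=O)C=C2OC)C1(C)C | intermediate
21 | (1R,5S,7R)-4-methoxy-8,8-dimethyl-1,5,7-tris(3-methylbut-2-en-1-yl)bicyclo[3.3.1]non-3-ene-2,9-dione | CC(C)=CC[C@@H]1C[C@]2(CC=C(C)C)C(=O)[C@@](CC=C(C)C)(C(=O)C=C2OC)C1(C)C | intermediate
22 | 3,4-dihydroxybenzoic acid | OC(=O)c1ccc(O)c(O)c1 | starting material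
23 | tert-butyldimethylsilyl 3,4-bis(tert-butyldimethylsilyloxy)benzoate | CC(C)(C)[Si](C)(C)OC(=O)c1ccc(O[Si](C)(C)C(C)(C)C)c(O[Si](C)(C)C(C)(C)C)c1 | intermediate
24 | 3,4-bis(tert-butyldimethylsilyloxy)benzoyl chloride | CC(C)(C)[Si](C)(C)Oc1ccc(C(Cl)=O)cc1O[Si](C)(C)C(C)(C)C | intermediate
25 | C3 vinyllithium of 21 | CC(C)=CC[C@@H]1C[C@]2(CC=C(C)C)C(=O)[C@@](CC=C(C)C)(C(=O)C([Li])=C2OC)C1(C)C | intermediate
26 | (1S,5S,7R)-3-[3,4-bis(tert-butyldimethylsilyloxy)benzoyl]-4-methoxy-8,8-dimethyl-1,5,7-tris(3-methylbut-2-en-1-yl)bicyclo[3.3.1]non-3-ene-2,9-dione | CC(C)=CC[C@@H]1C[C@]2(CC=C(C)C)C(=O)[C@@](CC=C(C)C)(C(=O)C(C(=O)c3ccc(O[Si](C)(C)C(C)(C)C)c(O[Si](C)(C)C(C)(C)C)c3)=C2OC)C1(C)C | intermediate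
27 | aristophenone A | CC(C)=CC[C@@H]1C[C@]2(CC=C(C)C)C(=O)[C@@](CC=C(C)C)(C(=O)C(C(=O)c3ccc(O)c(O)c3)=C2O)C1(C)C | target

**Step count and risks**

Total steps: 14. Longest linear sequence: 11 steps (1–4, 6–10, 13, 14).

Steps most likely to fail:

1. Step 8 (Proposed new method). What may go wrong:
   - The C8 cation equivalent may lose a proton or undergo a 1,2-hydride shift from C7, giving alkene isomers, erosion at C7 or a five-membered closure.
   - It may be captured by fluoride instead of by C1.
   - The enol ethers may be attacked by the oxidant or by traces of acid.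

   Fallback with known chemistry, setting out from 15: radical bis-allylic oxidation of the ring CH2 (Rh2(cap)4 cat., t-BuOOH) would give the cross-conjugated 3,5-dimethoxy-4,4-dialkylcyclohexa-2,5-dienone F1. Mukaiyama hydration (Co(acac)2 cat., PhSiH3, O2, i-PrOH), which hydrates 1,1-disubstituted alkenes in preference to trisubstituted ones, would give tertiary alcohol F2. Ionisation with TiCl4 and 2,6-di-tert-butyl-4-methylpyridine (CH2Cl2, −78 °C; an intramolecular Reetz-type SN1 tert-alkylation of an enol ether) would close the same C1–C8 bond. After loss of the O-methyl group the sequence comes back to the route at 19, so step 9 is no longer needed.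

2. Step 6. What may go wrong: E2 elimination of the β-branched iodide by the strongly basic dienyl anion, or slow SN2. Fallback, setting out from 9: zinc insertion (Zn dust, LiCl, THF) would give lavandulylzinc iodide F3. Negishi coupling with commercial 2-bromo-1,3-dimethoxybenzene (Pd(OAc)2, SPhos, THF, 50 °C) would give 2-lavandulyl-1,3-dimethoxybenzene F4. Birch reduction (Li, NH3, t-BuOH, THF, −78 °C), which leaves isolated alkenes alone, comes back to the route at 13.

3. Step 10. What may go wrong: slow SN2 capture of the hindered bridgehead anion next to the gem-dimethyl carbon, or competing deprotonation at C3. Fallback, setting out from 19: LDA then I2 (THF, −78 °C) would give bridgehead iodide F5, since iodine is a small and fast electrophile. Keck radical allylation (allyltributylstannane, AIBN, PhH, 80 °C) would give bridgehead allyl compound F6 without an SN2 step. Cross-metathesis with 2-methyl-2-butene (Grubbs II, CH2Cl2, 40 °C) turns allyl into prenyl and comes back to the route at 21.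

Further compounds

F1 | step 8 | 3,5-dimethoxy-4-(3-methylbut-2-en-1-yl)-4-[(2R)-5-methyl-2-(prop-1-en-2-yl)hex-4-en-1-yl]cyclohexa-2,5-dien-1-one | COC1=CC(=O)C=C(OC)C1(CC=C(C)C)C[C@@H](CC=C(C)C)C(C)=C
F2 | step 8 | 4-[(2R)-2-(2-hydroxypropan-2-yl)-5-methylhex-4-en-1-yl]-3,5-dimethoxy-4-(3-methylbut-2-en-1-yl)cyclohexa-2,5-dien-1-one | COC1=CC(=O)C=C(OC)C1(CC=C(C)C)C[C@@H](CC=C(C)C)C(C)(C)O
F3 | step 6 | (S)-lavandulylzinc iodide | CC(C)=CC[C@H](C[Zn]I)C(C)=C
F4 | step 6 | 1,3-dimethoxy-2-[(2R)-5-methyl-2-(prop-1-en-2-yl)hex-4-en-1-yl]benzene | COc1cccc(OC)c1C[C@@H](CC=C(C)C)C(C)=C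
F5 | step 10 | (1S,5S,7R)-1-iodo-4-methoxy-8,8-dimethyl-5,7-bis(3-methylbut-2-en-1-yl)bicyclo[3.3.1]non-3-ene-2,9-dione | CC(C)=CC[C@@H]1C[C@]2(CC=C(C)C)C(=O)[C@@](I)(C(=O)C=C2OC)C1(C)C
F6 | step 10 | (1R,5S,7R)-1-allyl-4-methoxy-8,8-dimethyl-5,7-bis(3-methylbut-2-en-1-yl)bicyclo[3.3.1]non-3-ene-2,9-dione | CC(C)=CC[C@@H]1C[C@]2(CC=C(C)C)C(=O)[C@@](CC=C)(C(=O)C=C2OC)C1(C)C
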